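Structural features

The target is a 1,4-naphthoquinone. Ring B (C1–C4) is an unsubstituted quinone ring, fused through C4a–C8a to the benzenoid ring A. Ring A carries four different groups in sequence: OMe on C5 (peri to C4=O), a six-carbon side chain on C6, H on C7 and a free OH on C8 (peri to C1=O and hydrogen-bonded to it). The side chain is attached through its carbinol carbon, the only stereocentre (R); this carbon is benzylic, esterified with 3-methylbut-2-enoic acid, and two carbons away from a trisubstituted alkene. The fragile elements are the quinone C2=C3 bond (a Michael acceptor, sensitive to base and nucleophiles), the benzylic C–O bond next to an electron-rich ring in every naphthalene-stage intermediate (ionisation and ring closure onto the alkene under acid), and the conjugated ester, whose double bond can move out of conjugation under strong base. The real difficulty is the substitution pattern, not the carbon count: the two para oxygens of ring A differ (methyl on the one beside the side chain, hydrogen on the other), the quinone must sit in the ring without the side chain, and the benzylic stereocentre must survive ring construction and oxidation. The key step exploits that in ring A the branched carbon C6 lies beside oxygenated C5 and the unsubstituted C7 beside oxygenated C8. C6–C7 can therefore come from a terminal alkyne (terminal carbon = C7), C8 from a carbene carbon that already bears its oxygen and is bonded to C8a of a benzene ring (the future ring B), and C5 from a carbonyl ligand that becomes a hydroxyl and bonds to C4a. Since the C5 and C8 oxygens then have different origins, they are distinguishable from the moment ring A exists.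

Logic of the disconnections

23 ⇒ 22. No skeletal bond is cut; the free C8 hydroxyl is traced back to an aryl ester with the same acyl group as the side chain. Ring A must be electron-poor and free of phenolic OH when ring B is oxidised, and using the same acyl group lets one acylation serve both oxygens. The forward step must be a methanolysis that removes only the aryl ester and leaves the alkyl ester and the quinone alone.

22 ⇒ 21. The quinone carbonyls at C1 and C4 are traced back to methyl ethers. A 1,4-dimethoxy ring is the form in which ring B survives organolithium, carbene, fluoride and carbonate chemistry, so all earlier work is done on a robust naphthalene. The forward oxidation must choose ring B over ring A and spare the trisubstituted alkene and the benzylic ester.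

21 ⇒ 19 + 20. Both acyl–oxygen bonds are cut, at the C8 oxygen and at the carbinol oxygen. This removes ten carbons that come from a bulk acid and leaves a diol. The forward step must acylate a peri-flanked naphthol and a secondary benzylic alcohol without shifting the conjugated double bond of the acyl group.

19 ⇒ 18. The two O–H bonds are traced back to an O–Si bond (carbinol) and an O–CH2CH2Si bond (C8). Both groups respond to fluoride, so one reagent frees both. The forward step needs fluoride to fragment the aryl ether as well as desilylate the carbinol, and the electron-rich naphthol must be kept from air.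

18 ⇒ 17. The O–CH3 bond at C5 is cut. In 17 this oxygen is the only free hydroxyl, so the methyl group has nowhere else to go. The forward step only has to alkylate a hindered, hydrogen-bonded naphthol.

17 ⇒ 7 + 15. Three ring bonds are cut: C7–C8, C5–C6 and C4a–C5, with C5 returned to a carbonyl ligand of chromium. The cut is made here because the sequence oxygenated carbon, branched carbon, CH, oxygenated carbon is what a carbonyl ligand, a terminal alkyne and an alkoxycarbene carbon deliver, with the two oxygens differently substituted. A tetrasubstituted, oxygen-differentiated naphthalene is reduced to a benzene-derived carbene complex and a seven-carbon alkyne that already holds the stereocentre. The forward step needs the right insertion regiochemistry, closure at the single free ortho carbon, carbonyl insertion in preference to five-ring formation, and conditions that leave the silyl ether, the alkene and the stereocentre untouched.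

7 ⇒ 5 ⇒ 1 + 2. First the bond between the carbene carbon and the silylethoxy oxygen is cut, then the aryl–acyl C–C bond (an aryl anion adding to a carbonyl ligand). This leads to two bulk chemicals. The forward steps need clean monolithiation of 1 and low-temperature handling of the acyloxycarbene stage, since the alkoxy group wanted here cannot be delivered by a stable alkylating agent.

15 ⇒ 13 ⇒ 12. The O–Si and C–Si groups are stripped, and the C–H bond of the stereocentre is traced back to a ketone. The stereocentre is thus created on a small, easily purified ynone and not on the arene. The forward reduction must select one enantioface; the silyl group on the alkyne terminus keeps the ynone stable and is removed afterwards.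

12 ⇒ 9 + 10, and 9 ⇒ 8. The bond between the carbonyl carbon and the alkyne carbon is cut (acyl cation equivalent plus acetylide), and the amide is traced to the acid. Both pieces are commercial. The forward steps need single addition (no tertiary alcohol) and no migration of the β,γ double bond into conjugation.

Other disconnections considered

Alternative 1: Ring B would be cut at C1–C8a and C4–C4a, leaving a benzyne of ring A and a four-carbon diene. In the forward direction a hindered lithium amide would deprotonate bromoarene A1 next to bromine (bromine on the future C8a, hydrogen on the future C4a). Loss of bromide would give the C4a–C8a aryne, which furan A2 would trap by [4+2] cycloaddition to give the oxygen-bridged dihydronaphthalene A3 as two bridgehead diastereomers that converge later.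
- In its favour: ring A is an ordinary benzene that carries the C5 methyl ether and a separately protected C8 oxygen from the start, so the para oxygens never need to be told apart afterwards. On this point it is better than the chosen plan. It is also better in using no chromium and no carbon monoxide chemistry.
- Equal: A2 is symmetric, so there is no regiochemical question, as in the chosen plan.
- Against: A1 is a pentasubstituted benzene whose chiral side chain must be built on the ring, so the stereocentre is set on a hindered aryl carbonyl compound and not on a small ynone. The amide base could also metalate C7–H between the silyloxy group and the side chain, with silyl migration. A3 is still two adjustments from a quinone: the oxygen bridge must be opened under acid (conditions that endanger the benzylic silyl ether and the alkene) and the resulting naphthol oxidised at its para position.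
- Comparison: after the ring-forming event the two plans need about the same number of steps. Before it the chosen plan is shorter, because 7 and 15 are each a few steps from bulk chemicals, and it forms three skeletal bonds, not two.

Alternative 2: Ring A would be cut at C4a–C5 and C8–C8a. The sodium salt of hydroxypyrone A4 (the enol form of the methoxy-substituted glutaconic anhydride, made with a hydride base) would add across one C=C of 1,4-benzoquinone A5 in a [4+2] sense. The adduct would decarboxylate and aromatise, and excess A5 would oxidise the naphthalenediol to quinone A6.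
- In its favour: A6 already has ring B as the quinone, the free C8 hydroxyl and the C5 methyl ether. Only desilylation and acylation of the carbinol would remain (the hydrogen-bonded peri hydroxyl is far less nucleophilic). After the key step this is clearly better than the chosen plan, which needs five steps including an oxidative demethylation.
- Equal: A5 is symmetric, so regiochemistry is no issue.
- Against: the precedent for this annulation lies with homophthalic anhydrides, whose anion is benzylic. The anion of a monocyclic α-methoxy glutaconic anhydride is less stabilised, and A5 is also a Michael acceptor and an oxidant toward it. A4 is a sensitive compound with no obvious short synthesis, and loss of its silyl group would invite butenolide formation.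
- Comparison: mechanistically the chosen plan is better supported. In step count after the key step alternative 2 is better. The total count is open, because it depends on what A4 costs.

Alternative 3: Only C8–C8a would be cut. Heating cyclobutenone A7 (aryl and methoxy on the sp3 ring carbon, side chain on the adjacent alkene carbon) in an aromatic solvent would open the four-membered ring, with the methoxy group turning outward and the aryl group inward. The arylvinylketene would then close onto the single free ortho carbon and tautomerise to naphthol A8.
- In its favour: A8 has the methyl group on the C5 oxygen and the free phenol at C8, the pattern of the target, so neither methylation nor removal of a carbene-derived group is needed. This is better than the chosen plan on this point. The step is metal-free, also better.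
- Equal: the site of ring closure is fixed by the same methoxy-blocked ortho position. The ring B oxidation problem (acylate the C8 hydroxyl, oxidise, deacylate) is unchanged.
- Against: only one skeletal bond is formed, so the other bonds of ring A must be built into A7. That requires site-selective addition of an aryl metal to one of two carbonyls of a monosubstituted cyclobutenedione and O-methylation of a hindered tertiary alkoxide. The N,N-diisopropylcarbamate on the carbinol is so robust that its removal needs hydride or strongly basic conditions and must precede oxidation of ring B.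
- Comparison: after the key step A8 needs about as many steps as 17. The way to A7 is longer and less convergent than the way to 7 and 15.

Key step: step 7

Remark on the chemistry: the carbinol carbon has the same CIP ranking (O > alkynyl or aryl carbon > CH2 > H) in 13–15, 17–19 and 21–23, so R in 15 corresponds to R in 23 and no inversion is needed; the structures of 7, 15 and 17 were checked against the target on this basis and on the oxygen pattern, and needed no correction.
Remark on notation: the η6-bound complex 16 cannot be written as one connected string and is listed as its two parts.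

Step 1
Reactants: 1 1,4-dimethoxybenzene; 2 hexacarbonylchromium, Cr(CO)6
Product: 5 tetramethylammonium pentacarbonyl(2,5-dimethoxybenzoyl)chromate, via 2,5-dimethoxyphenyllithium 3 (not isolated), via lithium acylchromate 4 (not isolated)
Conditions: n-BuLi, TMEDA, THF, 0 °C → rt; add to 2, 0 °C → rt; then Me4NBr, H2O
Reagents that add atoms: tetramethylammonium bromide, C[N+](C)(C)C.[Br-]
Why: Methoxy-directed ortho-lithiation of 1 and addition of the aryllithium to a carbonyl ligand of 2 (first half of the Fischer carbene synthesis) should give the acylchromate; cation exchange turns it into a storable, weighable ammonium salt that is acylated cleanly in the next step.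

Step 2
Reactants: 5 tetramethylammonium pentacarbonyl(2,5-dimethoxybenzoyl)chromate
Product: 7 pentacarbonyl{(2,5-dimethoxyphenyl)[2-(trimethylsilyl)ethoxy]methylidene}chromium, via acetoxycarbene complex 6 (not isolated)
Conditions: AcBr, CH2Cl2, −40 °C; then Me3SiCH2CH2OH, −40 → −10 °C
Reagents that add atoms: 2-(trimethylsilyl)ethanol, C[Si](C)(C)CCO
Why: O-acylation of the acylchromate gives a strongly electrophilic acyloxycarbene, and the primary alcohol displaces acetate by addition–elimination at the carbene carbon (acyloxy/alkoxy exchange variant of the Fischer carbene synthesis); this route is chosen because no stable oxonium salt or triflate exists for the 2-(trimethylsilyl)ethyl group.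

Step 3
Reactants: 8 4-methylpent-3-enoic acid
Product: 9 N-methoxy-N,4-dimethylpent-3-enamide
Conditions: CDI, CH2Cl2, rt; then MeONHMe·HCl, rt
Reagents that add atoms: N,O-dimethylhydroxylamine hydrochloride, CNOC.Cl
Why: Weinreb amide formation through the acyl imidazolide; the near-neutral activation should avoid migration of the β,γ double bond into conjugation.

Step 4
Reactants: 9 N-methoxy-N,4-dimethylpent-3-enamide; 10 ethynyltrimethylsilane
Product: 12 6-methyl-1-(trimethylsilyl)hept-5-en-1-yn-3-one, via lithium (trimethylsilyl)acetylide 11 (not isolated)
Conditions: n-BuLi, THF, −78 °C; then 9, −78 → −20 °C; cold 1 M HCl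
Reagents that add atoms: none
Why: Weinreb ketone synthesis: the acetylide adds once and the N-methoxy chelate holds the tetrahedral intermediate until the quench, so no tertiary alcohol should form; the cold acidic quench avoids base-mediated conjugation of the skipped enone.

Step 5
Reactants: 12 6-methyl-1-(trimethylsilyl)hept-5-en-1-yn-3-one
Product: 13 (3R)-6-methyl-1-(trimethylsilyl)hept-5-en-1-yn-3-ol
Conditions: Ru[(R,R)-TsDPEN](p-cymene) (2 mol %), i-PrOH, rt
Reagents that add atoms: none
Why: Noyori asymmetric transfer hydrogenation of an α,β-acetylenic ketone with the 16-electron amido complex (made beforehand from RuCl[(R,R)-TsDPEN](p-cymene) and KOH; TsDPEN = N-tosyl-1,2-diphenylethane-1,2-diamine) and 2-propanol as hydride source; the alkynyl group takes the place an aryl group takes in aryl ketone reductions, so the (R,R)-ligand should deliver hydride to the face that gives the R carbinol, without touching the C≡C bond or the alkene. An oxazaborolidine–borane reduction is avoided because its sense depends on whether the silylalkynyl or the alkyl group acts as the larger substituent.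

Step 6
Reactants: 13 (3R)-6-methyl-1-(trimethylsilyl)hept-5-en-1-yn-3-ol
Product: 15 tert-butyldimethyl{[(3R)-6-methylhept-5-en-1-yn-3-yl]oxy}silane, via bis-silylated alkynol 14 (not isolated)
Conditions: TBSCl, imidazole, DMF, rt; then MeOH, K2CO3, rt
Reagents that add atoms: tert-butyldimethylsilyl chloride, CC(C)(C)[Si](C)(C)Cl
Why: O-silylation of the secondary alcohol, then carbonate-catalysed methanolysis of the alkynyl C–Si bond in the same flask, which leaves the hindered O–Si bond intact; telescoping avoids isolating a small volatile alkynol, and the stereocentre is not involved.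

Step 7
Reactants: 7 pentacarbonyl{(2,5-dimethoxyphenyl)[2-(trimethylsilyl)ethoxy]methylidene}chromium; 15 tert-butyldimethyl{[(3R)-6-methylhept-5-en-1-yn-3-yl]oxy}silane
Product: 17 2-[(1R)-1-(tert-butyldimethylsilyloxy)-4-methylpent-3-enyl]-5,8-dimethoxy-4-[2-(trimethylsilyl)ethoxy]naphthalen-1-ol, via Cr(CO)3-bound naphthol 16 (not isolated)
Conditions: 15 (1.3 equiv), THF (0.1 M), 50 °C, argon; then air, Et2O, rt, filtration through silica
Reagents that add atoms: none
Why: Thermal loss of one carbonyl ligand from 7 (eased by transient chelation of the ortho methoxy group) opens a site for 15, which inserts into the Cr=C bond with its unsubstituted carbon bonded to the carbene carbon (C7–C8), because the carbon bearing the bulky silyloxyalkyl group stays away from the substituted carbene carbon. A carbonyl ligand then inserts at the substituted alkyne carbon (C5–C6) to give a chromium-bound vinylketene, and a 6π-electrocyclisation of the ketene carbon onto the only free ortho carbon of the aryl group (C4a–C5), followed by enolisation, gives the Cr(CO)3-bound 4-alkoxy-1-naphthol 16. Stirring in air oxidises the zerovalent chromium and releases 17. The closest known reaction type is the Dötz benzannulation of aryl(alkoxy)carbene chromium complexes with terminal propargylic silyl ethers. Ring A is the one ring closed, as a six-membered carbocycle by electrocyclic closure of the metal-templated ketene (a [3+2+1] assembly of carbene carbon plus aryl C=C, alkyne and CO). No stereocentre is formed; the carbinol centre of 15 is a spectator under these neutral conditions and is carried over as R. The selectivities needed are the insertion regiochemistry (secured by the steric bias of a terminal alkyne), the site of ring closure (the other ortho position is blocked by OMe) and carbonyl insertion over five-ring formation (favoured by chromium, THF and moderate temperature), so the new hydroxyl lies on C5 beside the side chain and the still-alkylated carbene oxygen on C8.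

Step 8
Reactants: 17 2-[(1R)-1-(tert-butyldimethylsilyloxy)-4-methylpent-3-enyl]-5,8-dimethoxy-4-[2-(trimethylsilyl)ethoxy]naphthalen-1-ol
Product: 18 tert-butyl{[(1R)-4-methyl-1-{1,5,8-trimethoxy-4-[2-(trimethylsilyl)ethoxy]naphthalen-2-yl}pent-3-en-1-yl]oxy}dimethylsilane
Conditions: MeI, Cs2CO3, DMF, rt
Reagents that add atoms: iodomethane, CI
Why: Williamson O-methylation of the only free hydroxyl (the peri-hydrogen-bonded, flanked naphthol, hence Cs2CO3 in DMF); the carbonate base should be too weak to cause silyl transfer from the neighbouring carbinol oxygen, and this step fixes the methyl group on the C5 oxygen.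

Step 9
Reactants: 18 tert-butyl{[(1R)-4-methyl-1-{1,5,8-trimethoxy-4-[2-(trimethylsilyl)ethoxy]naphthalen-2-yl}pent-3-en-1-yl]oxy}dimethylsilane
Product: 19 3-[(1R)-1-hydroxy-4-methylpent-3-enyl]-4,5,8-trimethoxynaphthalen-1-ol
Conditions: Bu4NF (5 equiv), THF, 0 → 60 °C, argon; degassed aqueous work-up
Reagents that add atoms: none
Why: Fluoride cleaves the O–Si bond of the TBS ether and attacks silicon of the 2-(trimethylsilyl)ethyl ether, which fragments to ethene and the naphtholate (the β-elimination used in silylethyl deprotections; the aryloxide is a competent leaving group on warming). The product is a 4-methoxy-1-naphthol and should be kept under argon and acylated at once.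

Step 10
Reactants: 19 3-[(1R)-1-hydroxy-4-methylpent-3-enyl]-4,5,8-trimethoxynaphthalen-1-ol; 20 3-methylbut-2-enoic acid
Product: 21 (1R)-4-methyl-1-{1,5,8-trimethoxy-4-[(3-methylbut-2-enoyl)oxy]naphthalen-2-yl}pent-3-enyl 3-methylbut-2-enoate
Conditions: 20 (3 equiv), DCC, DMAP (cat.), CH2Cl2, 0 °C → rt
Reagents that add atoms: none
Why: Steglich esterification of the naphthol and the secondary alcohol with the same acid; the mild, weakly basic conditions should keep the acyl double bond in conjugation, and the aryl ester deactivates ring A for the oxidation that follows.

Step 11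
Reactants: 21 (1R)-4-methyl-1-{1,5,8-trimethoxy-4-[(3-methylbut-2-enoyl)oxy]naphthalen-2-yl}pent-3-enyl 3-methylbut-2-enoate
Product: 22 (1R)-1-{1-methoxy-4-[(3-methylbut-2-enoyl)oxy]-5,8-dioxo-5,8-dihydronaphthalen-2-yl}-4-methylpent-3-enyl 3-methylbut-2-enoate
Conditions: (NH4)2Ce(NO3)6 (2.5 equiv), MeCN/H2O, 0 °C, short reaction time
Reagents that add atoms: water, O
Why: Oxidative demethylation of a 1,4-dimethoxyarene by tetravalent cerium (two one-electron oxidations, water adds at the methoxy-bearing carbons, methanol leaves). Ring B with two para methoxy groups is the electron-rich ring, whereas ring A is deactivated by the aryl ester and cannot become a quinone without losing an acyl group, so the quinone should form in ring B; a short reaction at 0 °C should spare the alkene and the benzylic ester.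

Step 12
Reactants: 22 (1R)-1-{1-methoxy-4-[(3-methylbut-2-enoyl)oxy]-5,8-dioxo-5,8-dihydronaphthalen-2-yl}-4-methylpent-3-enyl 3-methylbut-2-enoate
Product: 23 (1R)-1-(4-hydroxy-1-methoxy-5,8-dioxo-5,8-dihydronaphthalen-2-yl)-4-methylpent-3-enyl 3-methylbut-2-enoate
Conditions: K2CO3 (1 equiv), MeOH, −10 → 0 °C, argon; then mild acidic work-up
Reagents that add atoms: none
Why: Base-mediated transesterification; the aryl ester has by far the better leaving group (a naphtholate peri to a quinone carbonyl), while the secondary alkyl ester is branched and its carbonyl is deactivated by conjugation, so one equivalent of carbonate in cold methanol should remove only the C8 acyl group. The stereocentre is not involved.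

Compound list

1 | 1,4-dimethoxybenzene | COc1ccc(OC)cc1 | starting material
2 | hexacarbonylchromium, Cr(CO)6 | O=C=[Cr](=C=O)(=C=O)(=C=O)(=C=O)=C=O | starting material
3 | 2,5-dimethoxyphenyllithium (formed in the flask, not isolated) | [Li]c1cc(OC)ccc1OC | intermediate
4 | lithium pentacarbonyl(2,5-dimethoxybenzoyl)chromate (formed in the flask, not isolated) | [Li+].COc1ccc(OC)c(c1)C([O-])=[Cr](=C=O)(=C=O)(=C=O)(=C=O)=C=O | intermediate
5 | tetramethylammonium pentacarbonyl(2,5-dimethoxybenzoyl)chromate | C[N+](C)(C)C.COc1ccc(OC)c(c1)C([O-])=[Cr](=C=O)(=C=O)(=C=O)(=C=O)=C=O | intermediate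
6 | pentacarbonyl[acetoxy(2,5-dimethoxyphenyl)methylidene]chromium (formed in the flask, not isolated) | COc1ccc(OC)c(c1)C(OC(C)=O)=[Cr](=C=O)(=C=O)(=C=O)(=C=O)=C=O | intermediate
7 | pentacarbonyl{(2,5-dimethoxyphenyl)[2-(trimethylsilyl)ethoxy]methylidene}chromium | COc1ccc(OC)c(c1)C(OCC[Si](C)(C)C)=[Cr](=C=O)(=C=O)(=C=O)(=C=O)=C=O | intermediate
8 | 4-methylpent-3-enoic acid | CC(C)=CCC(=O)O | starting material
9 | N-methoxy-N,4-dimethylpent-3-enamide | CON(C)C(=O)CC=C(C)C | intermediate
10 | ethynyltrimethylsilane | C#C[Si](C)(C)C | starting material
11 | lithium (trimethylsilyl)acetylide (formed in the flask, not isolated) | [Li]C#C[Si](C)(C)C | intermediate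
12 | 6-methyl-1-(trimethylsilyl)hept-5-en-1-yn-3-one | C[Si](C)(C)C#CC(=O)CC=C(C)C | intermediate
13 | (3R)-6-methyl-1-(trimethylsilyl)hept-5-en-1-yn-3-ol | C[Si](C)(C)C#C[C@@H](CC=C(C)C)O | intermediate
14 | tert-butyldimethyl{[(3R)-6-methyl-1-(trimethylsilyl)hept-5-en-1-yn-3-yl]oxy}silane (formed in the flask, not isolated) | C[Si](C)(C)C#C[C@@H](CC=C(C)C)O[Si](C)(C)C(C)(C)C | intermediate
15 | tert-butyldimethyl{[(3R)-6-methylhept-5-en-1-yn-3-yl]oxy}silane | C#C[C@@H](CC=C(C)C)O[Si](C)(C)C(C)(C)C | intermediate
16 | tricarbonylchromium η6-complex of 17, Cr(CO)3 on the new ring (formed in the flask, not isolated; written as its two parts) | Oc1c([C@@H](CC=C(C)C)O[Si](C)(C)C(C)(C)C)cc(OCC[Si](C)(C)C)c2c(OC)ccc(OC)c12.O=C=[Cr](=C=O)=C=O | intermediate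
17 | 2-[(1R)-1-(tert-butyldimethylsilyloxy)-4-methylpent-3-enyl]-5,8-dimethoxy-4-[2-(trimethylsilyl)ethoxy]naphthalen-1-ol | Oc1c([C@@H](CC=C(C)C)O[Si](C)(C)C(C)(C)C)cc(OCC[Si](C)(C)C)c2c(OC)ccc(OC)c12 | intermediate
18 | tert-butyl{[(1R)-4-methyl-1-{1,5,8-trimethoxy-4-[2-(trimethylsilyl)ethoxy]naphthalen-2-yl}pent-3-en-1-yl]oxy}dimethylsilane | COc1c([C@@H](CC=C(C)C)O[Si](C)(C)C(C)(C)C)cc(OCC[Si](C)(C)C)c2c(OC)ccc(OC)c12 | intermediate
19 | 3-[(1R)-1-hydroxy-4-methylpent-3-enyl]-4,5,8-trimethoxynaphthalen-1-ol | COc1c([C@@H](CC=C(C)C)O)cc(O)c2c(OC)ccc(OC)c12 | intermediate
20 | 3-methylbut-2-enoic acid | CC(C)=CC(=O)O | starting material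
21 | (1R)-4-methyl-1-{1,5,8-trimethoxy-4-[(3-methylbut-2-enoyl)oxy]naphthalen-2-yl}pent-3-enyl 3-methylbut-2-enoate | COc1c([C@@H](CC=C(C)C)OC(=O)C=C(C)C)cc(OC(=O)C=C(C)C)c2c(OC)ccc(OC)c12 | intermediate
22 | (1R)-1-{1-methoxy-4-[(3-methylbut-2-enoyl)oxy]-5,8-dioxo-5,8-dihydronaphthalen-2-yl}-4-methylpent-3-enyl 3-methylbut-2-enoate | COc1c([C@@H](CC=C(C)C)OC(=O)C=C(C)C)cc(OC(=O)C=C(C)C)c2c1C(=O)C=CC2=O | intermediate
23 | (1R)-1-(4-hydroxy-1-methoxy-5,8-dioxo-5,8-dihydronaphthalen-2-yl)-4-methylpent-3-enyl 3-methylbut-2-enoate (8-hydroxy-5-methoxy-6-substituted naphthalene-1,4-dione in the ring numbering used above) | COc1c([C@@H](CC=C(C)C)OC(=O)C=C(C)C)cc(O)c2c1C(=O)C=CC2=O | target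

Total step count: 12. Longest linear sequence: 10 steps (steps 3–12, from 8 to 23); the carbene branch (steps 1 and 2) joins at step 7.

Steps least certain to work

Step 7 (key step). After alkyne insertion the vinylcarbene may collapse without carbonyl insertion (five-ring formation onto the aryl group) or start oligomerisation of the terminal alkyne; both are favoured by a bulky alkoxy group on the carbene carbon. In addition, the very electron-rich 4-alkoxy-1-naphthol may be oxidised past 17 while the Cr(CO)3 unit is removed in air. The fallback sets out from 7 and 15 and comes back at 19; it makes the oxidation deliberate and differentiates the two oxygens by sterics afterwards.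
- The benzannulation mixture is not aired but treated with (NH4)2Ce(NO3)6 in cold aqueous MeCN. This converts 17, with loss of the silylethanol, into the ring A quinone 2-[(1R)-1-(tert-butyldimethylsilyloxy)-4-methylpent-3-enyl]-5,8-dimethoxynaphthalene-1,4-dione F1, whose electron-poor core protects the dimethoxy ring from further oxidation.
- Na2S2O4 (two-phase, argon) reduces it to 2-[(1R)-1-(tert-butyldimethylsilyloxy)-4-methylpent-3-enyl]-5,8-dimethoxynaphthalene-1,4-diol F2.
- TIPSCl and imidazole silylate the less hindered hydroxyl (the one flanked by C–H, the future C8 oxygen), giving 2-[(1R)-1-(tert-butyldimethylsilyloxy)-4-methylpent-3-enyl]-5,8-dimethoxy-4-(triisopropylsilyloxy)naphthalen-1-ol F3.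
- MeI and Cs2CO3 methylate the remaining hydroxyl beside the side chain, giving tert-butyldimethyl{[(1R)-4-methyl-1-{1,5,8-trimethoxy-4-[(triisopropylsilyl)oxy]naphthalen-2-yl}pent-3-en-1-yl]oxy}silane F4.
- Bu4NF at 0 °C → rt removes both silyl ethers and gives 19.

Step 2. The acetoxycarbene 6 may decompose before the alcohol has displaced acetate, and the product carbene may be dealkylated by bromide attacking silicon (loss of ethene, return to the acylchromate). The fallback sets out from 5 and comes back at 19; it uses the methoxy carbene and so also removes the bulky alkoxy group that burdens step 7.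
- 5 is O-methylated with methyl trifluoromethanesulfonate (CH2Cl2, 0 °C) to pentacarbonyl[(2,5-dimethoxyphenyl)(methoxy)methylidene]chromium F5.
- Benzannulation of F5 with 15 (THF, 50 °C) gives 2-[(1R)-1-(tert-butyldimethylsilyloxy)-4-methylpent-3-enyl]-4,5,8-trimethoxynaphthalen-1-ol F6, which is not isolated.
- The same cerium work-up converts F6, with loss of methanol, into quinone F1, and from F1 the sequence of the step 7 fallback leads to 19.

Step 9. Fragmentation of the aryl 2-(trimethylsilyl)ethyl ether may be incomplete at a temperature the molecule tolerates, and the liberated electron-rich naphtholate may undergo oxidative coupling or decomposition in hot basic fluoride. The fallback sets out from 18 and comes back at 21; it changes the order of events so that the free naphthol never accumulates.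
- Bu4NF (1.1 equiv, 0 °C) removes only the TBS group, giving (1R)-4-methyl-1-{1,5,8-trimethoxy-4-[2-(trimethylsilyl)ethoxy]naphthalen-2-yl}pent-3-en-1-ol F7.
- Steglich acylation with 20 gives (1R)-4-methyl-1-{1,5,8-trimethoxy-4-[2-(trimethylsilyl)ethoxy]naphthalen-2-yl}pent-3-enyl 3-methylbut-2-enoate F8.
- CsF in DMF at 80 °C in the presence of 3-methylbut-2-enoic anhydride fragments the aryl ether, and the naphtholate is acylated as it forms, giving 21.

Step 12. The methanolysis may fail to discriminate between the aryl and the alkyl ester, and methoxide may add to the unsubstituted C2=C3 bond of the quinone. The fallback sets out from 22 and comes back at 23; it takes the electrophilic quinone out of play during the ester cleavage.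
- Na2S2O4 (two-phase, argon) reduces 22 to (1R)-1-{5,8-dihydroxy-1-methoxy-4-[(3-methylbut-2-enoyl)oxy]naphthalen-2-yl}-4-methylpent-3-enyl 3-methylbut-2-enoate F9.
- K2CO3 in cold MeOH under argon cleaves the aryl ester (wherever the acyl group sits after a possible peri shift), giving (1R)-1-(4,5,8-trihydroxy-1-methoxynaphthalen-2-yl)-4-methylpent-3-enyl 3-methylbut-2-enoate F10.
- Admission of air (or Ag2O) reoxidises the free hydroquinone of ring B, which alone can form a quinone without losing a methyl group, to 23.

Further compounds

F1 | step 7 | 2-[(1R)-1-(tert-butyldimethylsilyloxy)-4-methylpent-3-enyl]-5,8-dimethoxynaphthalene-1,4-dione | COc1ccc(OC)c2c1C(=O)C=C([C@@H](CC=C(C)C)O[Si](C)(C)C(C)(C)C)C2=O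
F2 | step 7 | 2-[(1R)-1-(tert-butyldimethylsilyloxy)-4-methylpent-3-enyl]-5,8-dimethoxynaphthalene-1,4-diol | COc1ccc(OC)c2c(O)c([C@@H](CC=C(C)C)O[Si](C)(C)C(C)(C)C)cc(O)c12
F3 | step 7 | 2-[(1R)-1-(tert-butyldimethylsilyloxy)-4-methylpent-3-enyl]-5,8-dimethoxy-4-(triisopropylsilyloxy)naphthalen-1-ol | Oc1c([C@@H](CC=C(C)C)O[Si](C)(C)C(C)(C)C)cc(O[Si](C(C)C)(C(C)C)C(C)C)c2c(OC)ccc(OC)c12
F4 | step 7 | tert-butyldimethyl{[(1R)-4-methyl-1-{1,5,8-trimethoxy-4-[(triisopropylsilyl)oxy]naphthalen-2-yl}pent-3-en-1-yl]oxy}silane | COc1c([C@@H](CC=C(C)C)O[Si](C)(C)C(C)(C)C)cc(O[Si](C(C)C)(C(C)C)C(C)C)c2c(OC)ccc(OC)c12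
F5 | step 2 | pentacarbonyl[(2,5-dimethoxyphenyl)(methoxy)methylidene]chromium | COc1ccc(OC)c(c1)C(OC)=[Cr](=C=O)(=C=O)(=C=O)(=C=O)=C=O
F6 | step 2 | 2-[(1R)-1-(tert-butyldimethylsilyloxy)-4-methylpent-3-enyl]-4,5,8-trimethoxynaphthalen-1-ol | Oc1c([C@@H](CC=C(C)C)O[Si](C)(C)C(C)(C)C)cc(OC)c2c(OC)ccc(OC)c12
F7 | step 9 | (1R)-4-methyl-1-{1,5,8-trimethoxy-4-[2-(trimethylsilyl)ethoxy]naphthalen-2-yl}pent-3-en-1-ol | COc1c([C@@H](CC=C(C)C)O)cc(OCC[Si](C)(C)C)c2c(OC)ccc(OC)c12
F8 | step 9 | (1R)-4-methyl-1-{1,5,8-trimethoxy-4-[2-(trimethylsilyl)ethoxy]naphthalen-2-yl}pent-3-enyl 3-methylbut-2-enoate | COc1c([C@@H](CC=C(C)C)OC(=O)C=C(C)C)cc(OCC[Si](C)(C)C)c2c(OC)ccc(OC)c12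
F9 | step 12 | (1R)-1-{5,8-dihydroxy-1-methoxy-4-[(3-methylbut-2-enoyl)oxy]naphthalen-2-yl}-4-methylpent-3-enyl 3-methylbut-2-enoate | COc1c([C@@H](CC=C(C)C)OC(=O)C=C(C)C)cc(OC(=O)C=C(C)C)c2c(O)ccc(O)c12
F10 | step 12 | (1R)-1-(4,5,8-trihydroxy-1-methoxynaphthalen-2-yl)-4-methylpent-3-enyl 3-methylbut-2-enoate | COc1c([C@@H](CC=C(C)C)OC(=O)C=C(C)C)cc(O)c2c(O)ccc(O)c12
A1 | alternative 1 | {2-bromo-5-[(1R)-1-(tert-butyldimethylsilyloxy)-4-methylpent-3-enyl]-4-methoxyphenoxy}triisopropylsilane | COc1cc(Br)c(O[Si](C(C)C)(C(C)C)C(C)C)cc1[C@@H](CC=C(C)C)O[Si](C)(C)C(C)(C)C
A2 | alternative 1 | furan | c1ccoc1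
A3 | alternative 1 | 5-methoxy-6-[(1R)-1-(tert-butyldimethylsilyloxy)-4-methylpent-3-enyl]-8-(triisopropylsilyloxy)-1,4-dihydro-1,4-epoxynaphthalene (both bridgehead diastereomers) | COc1c([C@@H](CC=C(C)C)O[Si](C)(C)C(C)(C)C)cc(O[Si](C(C)C)(C(C)C)C(C)C)c2c1C1C=CC2O1
A4 | alternative 2 | 6-hydroxy-5-methoxy-4-[(1R)-1-(tert-butyldimethylsilyloxy)-4-methylpent-3-enyl]-2H-pyran-2-one | COC1=C(O)OC(=O)C=C1[C@@H](CC=C(C)C)O[Si](C)(C)C(C)(C)C
A5 | alternative 2 | 1,4-benzoquinone | O=C1C=CC(=O)C=C1
A6 | alternative 2 | 8-hydroxy-5-methoxy-6-[(1R)-1-(tert-butyldimethylsilyloxy)-4-methylpent-3-enyl]naphthalene-1,4-dione | COc1c([C@@H](CC=C(C)C)O[Si](C)(C)C(C)(C)C)cc(O)c2c1C(=O)C=CC2=O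
A7 | alternative 3 | (1R)-1-[4-(2,5-dimethoxyphenyl)-4-methoxy-3-oxocyclobut-1-en-1-yl]-4-methylpent-3-enyl N,N-diisopropylcarbamate (either configuration at the ring carbon) | COc1ccc(OC)c(c1)C1(OC)C(=O)C=C1[C@@H](CC=C(C)C)OC(=O)N(C(C)C)C(C)C
A8 | alternative 3 | (1R)-1-(4-hydroxy-1,5,8-trimethoxynaphthalen-2-yl)-4-methylpent-3-enyl N,N-diisopropylcarbamate | COc1c([C@@H](CC=C(C)C)OC(=O)N(C(C)C)C(C)C)cc(O)c2c(OC)ccc(OC)c12
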